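The route hinges on disconnecting C13–C14 (chain numbered C1, the CH2 on the furan ring, to C16, the isopropyl CH). The acyclic array C14(=O)–C13H2–C12(Me)=C11H is the signature of a one-carbon [2,3] shift: heating a C11-hydroxylated 2-methylallyl alcohol with DMF dimethyl acetal should forge C13–C14 and the E C11=C12 alkene at once, delivering a dimethylamide as a masked isobutyl ketone. The precursor is the TBS-protected isopropenyl carbinol made from (S)-citronellol, which supplies C8. The furan ring and C1–C5 arrive later by α-selective allylbarium addition to the C6 aldehyde; isobutyllithium and a final oxidation complete the dione.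

Key step: step 4

Remark on the chemistry: C8 (S) is taken unchanged from (S)-citronellol of high enantiomeric purity. The carbinol centres made in steps 3 (C11) and 10 (C6) are carried as epimer mixtures because steps 4 and 12 erase them. The amide is kept through the fragment union so that the allylbarium reagent meets an aldehyde but no ketone.

**Step 1**
Reactants: 1 (S)-citronellol
Product: 2 tert-butyl{[(3S)-3,7-dimethyloct-6-en-1-yl]oxy}dimethylsilane
Conditions: TBSCl, imidazole, CH2Cl2, 0 °C → rt
Reagents that add atoms: tert-butyldimethylsilyl chloride, CC(C)(C)[Si](C)(C)Cl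
Why: Imidazole-promoted silylation of an unhindered primary alcohol is routine and leaves the alkene and C8 untouched.

**Step 2**
Reactants: 2 tert-butyl{[(3S)-3,7-dimethyloct-6-en-1-yl]oxy}dimethylsilane
Product: 4 (4S)-6-[(tert-butyldimethylsilyl)oxy]-4-methylhexanal, via secondary ozonide 3 (not isolated)
Conditions: O3, CH2Cl2, −78 °C; then PPh3, −78 °C → rt
Reagents that add atoms: ozone, [O-][O+]=O
Why: Criegee ozonolysis of the only alkene followed by phosphine reduction of the ozonide should give the C11 aldehyde, with the silyl ether inert and C8 too far from the carbonyl to epimerise.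

**Step 3**
Reactants: 4 (4S)-6-[(tert-butyldimethylsilyl)oxy]-4-methylhexanal; 5 isopropenylmagnesium bromide
Product: 6 (6S)-8-[(tert-butyldimethylsilyl)oxy]-2,6-dimethyloct-1-en-3-ol (both C3 epimers)
Conditions: THF, −78 → 0 °C; then H2O
Reagents that add atoms: none
Why: Grignard 1,2-addition to an unhindered aldehyde installs C12, its methyl and C13; the new C11 carbinol centre is deliberately uncontrolled because step 4 destroys it.

**Step 4**
Reactants: 6 (6S)-8-[(tert-butyldimethylsilyl)oxy]-2,6-dimethyloct-1-en-3-ol; 7 N,N-dimethylformamide dimethyl acetal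
Product: 10 (3E,7S)-9-[(tert-butyldimethylsilyl)oxy]-N,N,3,7-tetramethylnon-3-enamide, via mixed formamide acetal 8 (not isolated), via alkoxy(dimethylamino)carbene 9 (not isolated)
Conditions: Me2NCH(OMe)2 (excess), xylenes, reflux (ca. 140 °C), MeOH distilled off
Reagents that add atoms: none
Why: The secondary allylic alcohol exchanges onto the formamide acetal to give mixed acetal 8, which loses a second methanol on heating to unmask the nucleophilic carbene 9; its carbene carbon (future C14) then bonds to the terminal methylene C13 while the C11–O bond breaks and the π bond moves to C11=C12, a concerted [2,3]-sigmatropic shift through a five-membered envelope transition state. The closest known reaction type is exactly this thermal rearrangement of allylic alcohols with DMF acetals to one-carbon-homologated β,γ-unsaturated N,N-dimethylamides. No ring is closed and no stereocentre is created: the C11 carbinol centre is consumed, so both epimers of 6 converge on one product, and C8 lies well away from the reacting atoms. The selectivity that matters is E over Z at the new trisubstituted alkene, which should be secured by the C10 chain taking the pseudo-equatorial site of the envelope, the pseudo-axial arrangement that leads to Z being the more crowded one. Chemoselectivity is not in question because the only other functional group is a primary silyl ether, inert to the neutral reagent at this temperature, and the carbonyl is formed already out of conjugation with the alkene.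

**Step 5**
Reactants: 10 (3E,7S)-9-[(tert-butyldimethylsilyl)oxy]-N,N,3,7-tetramethylnon-3-enamide
Product: 11 (3E,7S)-9-hydroxy-N,N,3,7-tetramethylnon-3-enamide
Conditions: TBAF, THF, 0 °C → rt
Reagents that add atoms: none
Why: Fluoride-driven desilylation of a primary TBS ether is reliable, and the tertiary amide is neither attacked nor acidic enough for the alkene to migrate.

**Step 6**
Reactants: 11 (3E,7S)-9-hydroxy-N,N,3,7-tetramethylnon-3-enamide
Product: 12 (3E,7S)-N,N,3,7-tetramethyl-9-oxonon-3-enamide
Conditions: Dess–Martin periodinane, pyridine, CH2Cl2, 0 °C → rt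
Reagents that add atoms: none
Why: Dess–Martin oxidation stops cleanly at the C6 aldehyde under near-neutral conditions, and C8 is β to the new carbonyl and so cannot epimerise.

**Step 7**
Reactants: 13 5-bromo-2-methylpent-2-ene; 14 3-bromofuran
Product: 16 3-(4-methylpent-3-en-1-yl)furan (perillene), via homoprenylmagnesium bromide 15 (not isolated)
Conditions: Mg, Et2O, reflux; then 14, NiCl2(dppp) (cat.), Et2O, 0 °C → reflux
Reagents that add atoms: none
Why: Kumada–Corriu coupling of a primary alkyl Grignard reagent with 3-bromofuran under NiCl2(dppp) catalysis is an established way to 3-alkylfurans, the chelating diphosphine suppressing β-hydride elimination.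

**Step 8**
Reactants: 16 3-(4-methylpent-3-en-1-yl)furan
Product: 17 (2E)-5-(furan-3-yl)-2-methylpent-2-en-1-ol
Conditions: SeO2 (cat.), t-BuOOH, salicylic acid (cat.), CH2Cl2, 0 °C → rt; then NaBH4, MeOH, 0 °C
Reagents that add atoms: tert-butyl hydroperoxide, CC(C)(C)OO (oxygen relayed through catalytic selenium dioxide, O=[Se]=O)
Why: SeO2/t-BuOOH allylic oxidation (ene reaction then [2,3] shift) is known to hydroxylate the E methyl of an isopropylidene terminus selectively, the borohydride wash returning any over-oxidised enal to the alcohol.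

**Step 9**
Reactants: 17 (2E)-5-(furan-3-yl)-2-methylpent-2-en-1-ol
Product: 19 3-[(3E)-5-chloro-4-methylpent-3-en-1-yl]furan, via allylic mesylate 18 (not isolated)
Conditions: MsCl, LiCl, 2,4,6-collidine, DMF, 0 °C
Reagents that add atoms: lithium chloride, [Li+].[Cl-]
Why: In situ mesylation and SN2 displacement by chloride at the primary allylic carbon gives the chloride without allylic transposition or loss of E geometry, under buffered conditions the furan tolerates.

**Step 10**
Reactants: 12 (3E,7S)-N,N,3,7-tetramethyl-9-oxonon-3-enamide; 19 3-[(3E)-5-chloro-4-methylpent-3-en-1-yl]furan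
Product: 21 (3E,7S,11E)-14-(furan-3-yl)-9-hydroxy-N,N,3,7,11-pentamethyltetradeca-3,11-dienamide (both C9 epimers), via allylbarium chloride 20 (not isolated)
Conditions: BaI2, lithium biphenylide (2 equiv), THF, rt (activated zerovalent barium); 19, −78 °C; 12, −78 °C; then H2O
Reagents that add atoms: none
Why: Allylbarium reagents formed at −78 °C from allylic chlorides and activated barium are known to keep their alkene geometry and to add to aldehydes at the α-carbon, which forms C5–C6 with the E C3=C4 alkene intact while the tertiary amide is left alone; the new C6 carbinol centre is uncontrolled and is removed in step 12.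

**Step 11**
Reactants: 21 (3E,7S,11E)-14-(furan-3-yl)-9-hydroxy-N,N,3,7,11-pentamethyltetradeca-3,11-dienamide; 22 isobutyllithium
Product: 24 (6E,10S,14E)-17-(furan-3-yl)-12-hydroxy-2,6,10,14-tetramethylheptadeca-6,14-dien-4-one (both C12 epimers), via dilithium hemiaminal alkoxide 23 (not isolated)
Conditions: i-BuLi (3 equiv), Et2O, −78 → −40 °C; then cold H2O (pH 7 buffer)
Reagents that add atoms: none
Why: Organolithium addition to an N,N-dimethylamide stops at a tetrahedral lithium adduct that releases the ketone only on aqueous work-up, so no tertiary alcohol should form; the first equivalent merely deprotonates the C6 hydroxyl, and the cold neutral quench keeps the C11=C12 alkene out of conjugation.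

**Step 12**
Reactants: 24 (6E,10S,14E)-17-(furan-3-yl)-12-hydroxy-2,6,10,14-tetramethylheptadeca-6,14-dien-4-one
Product: 25 idiadione, (6E,10S,14E)-17-(furan-3-yl)-2,6,10,14-tetramethylheptadeca-6,14-diene-4,12-dione
Conditions: Dess–Martin periodinane, pyridine, CH2Cl2, 0 °C → rt
Reagents that add atoms: none
Why: Pyridine-buffered Dess–Martin oxidation converts the homoallylic C6 carbinol into the β,γ-unsaturated ketone without acid or base strong enough to move either alkene or to harm the furan.

**Compound list**

1 | (S)-citronellol, (3S)-3,7-dimethyloct-6-en-1-ol | OCC[C@@H](C)CCC=C(C)C | starting material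
2 | tert-butyl{[(3S)-3,7-dimethyloct-6-en-1-yl]oxy}dimethylsilane | CC(C)=CCC[C@H](C)CCO[Si](C)(C)C(C)(C)C | intermediate
3 | tert-butyl{[(3S)-5-(5,5-dimethyl-1,2,4-trioxolan-3-yl)-3-methylpentyl]oxy}dimethylsilane (secondary ozonide, either configuration at the ring CH) | CC1(C)OOC(CC[C@H](C)CCO[Si](C)(C)C(C)(C)C)O1 | intermediate
4 | (4S)-6-[(tert-butyldimethylsilyl)oxy]-4-methylhexanal | O=CCC[C@H](C)CCO[Si](C)(C)C(C)(C)C | intermediate
5 | isopropenylmagnesium bromide | C=C(C)[Mg]Br | starting material
6 | (6S)-8-[(tert-butyldimethylsilyl)oxy]-2,6-dimethyloct-1-en-3-ol (both C3 epimers) | C=C(C)C(O)CC[C@H](C)CCO[Si](C)(C)C(C)(C)C | intermediate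
7 | N,N-dimethylformamide dimethyl acetal | COC(OC)N(C)C | starting material
8 | 1-{[(6S)-8-[(tert-butyldimethylsilyl)oxy]-2,6-dimethyloct-1-en-3-yl]oxy}-1-methoxy-N,N-dimethylmethanamine (mixed formamide acetal) | C=C(C)C(OC(OC)N(C)C)CC[C@H](C)CCO[Si](C)(C)C(C)(C)C | intermediate
9 | {[(6S)-8-[(tert-butyldimethylsilyl)oxy]-2,6-dimethyloct-1-en-3-yl]oxy}(dimethylamino)methylidene (carbene) | C=C(C)C(O[C]N(C)C)CC[C@H](C)CCO[Si](C)(C)C(C)(C)C | intermediate
10 | (3E,7S)-9-[(tert-butyldimethylsilyl)oxy]-N,N,3,7-tetramethylnon-3-enamide | CN(C)C(=O)C/C(C)=C/CC[C@H](C)CCO[Si](C)(C)C(C)(C)C | intermediate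
11 | (3E,7S)-9-hydroxy-N,N,3,7-tetramethylnon-3-enamide | CN(C)C(=O)C/C(C)=C/CC[C@H](C)CCO | intermediate
12 | (3E,7S)-N,N,3,7-tetramethyl-9-oxonon-3-enamide | CN(C)C(=O)C/C(C)=C/CC[C@H](C)CC=O | intermediate
13 | 5-bromo-2-methylpent-2-ene | CC(C)=CCCBr | starting material
14 | 3-bromofuran | Brc1ccoc1 | starting material
15 | (4-methylpent-3-en-1-yl)magnesium bromide | CC(C)=CCC[Mg]Br | intermediate
16 | 3-(4-methylpent-3-en-1-yl)furan (perillene) | CC(C)=CCCc1ccoc1 | intermediate
17 | (2E)-5-(furan-3-yl)-2-methylpent-2-en-1-ol | OC/C(C)=C/CCc1ccoc1 | intermediate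
18 | (2E)-5-(furan-3-yl)-2-methylpent-2-en-1-yl methanesulfonate | CS(=O)(=O)OC/C(C)=C/CCc1ccoc1 | intermediate
19 | 3-[(3E)-5-chloro-4-methylpent-3-en-1-yl]furan | ClC/C(C)=C/CCc1ccoc1 | intermediate
20 | [(2E)-5-(furan-3-yl)-2-methylpent-2-en-1-yl]barium chloride | Cl[Ba]C/C(C)=C/CCc1ccoc1 | intermediate
21 | (3E,7S,11E)-14-(furan-3-yl)-9-hydroxy-N,N,3,7,11-pentamethyltetradeca-3,11-dienamide (both C9 epimers) | CN(C)C(=O)C/C(C)=C/CC[C@H](C)CC(O)C/C(C)=C/CCc1ccoc1 | intermediate
22 | isobutyllithium | [Li]CC(C)C | starting material
23 | dilithium 4,12-bis-alkoxide of (6E,10S,14E)-4-(dimethylamino)-17-(furan-3-yl)-2,6,10,14-tetramethylheptadeca-6,14-diene-4,12-diol | [Li+].[Li+].CN(C)C([O-])(CC(C)C)C/C(C)=C/CC[C@H](C)CC([O-])C/C(C)=C/CCc1ccoc1 | intermediate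
24 | (6E,10S,14E)-17-(furan-3-yl)-12-hydroxy-2,6,10,14-tetramethylheptadeca-6,14-dien-4-one (both C12 epimers) | CC(C)CC(=O)C/C(C)=C/CC[C@H](C)CC(O)C/C(C)=C/CCc1ccoc1 | intermediate
25 | idiadione, (6E,10S,14E)-17-(furan-3-yl)-2,6,10,14-tetramethylheptadeca-6,14-diene-4,12-dione | C/C(=C\CC[C@H](C)CC(=O)C/C(C)=C/CCc1ccoc1)CC(=O)CC(C)C | target

**Step count**

Total step count: 12.
Longest linear sequence: 9 steps (steps 1–6 and 10–12, from 1); the furan fragment 19 takes 3 steps (7–9).

**Steps most likely to fail**

**Step 4.** The mixed acetal or carbene may be diverted before the shift (elimination to a diene, formate ester formation), or the geometric control may be incomplete so that some Z alkene forms through the pseudo-axial envelope.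

The fallback sets out from aldehyde 4 and comes back to the route at amide 10; it fixes the alkene by olefination and then adds C14 by Arndt–Eistert homologation.
- A Wittig reaction of 4 with the stabilised ylide Ph3P=C(CH3)CO2Et in warm toluene should give ethyl (2E,6S)-8-[(tert-butyldimethylsilyl)oxy]-2,6-dimethyloct-2-enoate F1 with reliable E geometry.
- Saponification (LiOH, THF/MeOH/H2O) would give (2E,6S)-8-[(tert-butyldimethylsilyl)oxy]-2,6-dimethyloct-2-enoic acid F2.
- Neutral activation with 1-chloro-N,N,2-trimethylpropenylamine would give (2E,6S)-8-[(tert-butyldimethylsilyl)oxy]-2,6-dimethyloct-2-enoyl chloride F3.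
- Trimethylsilyldiazomethane would convert F3 into (3E,7S)-9-[(tert-butyldimethylsilyl)oxy]-1-diazo-3,7-dimethylnon-3-en-2-one F4.
- Photochemical Wolff rearrangement of F4 in THF containing dimethylamine should proceed through (3E,7S)-9-[(tert-butyldimethylsilyl)oxy]-3,7-dimethylnona-1,3-dien-1-one F5 (the vinylketene, not isolated). The alkenyl group migrates with retention of geometry, and amine capture with kinetic α-protonation should give 10.

**Step 10.** The allylbarium may lose regiocontrol (attack through the γ-carbon) or geometric integrity if it equilibrates above −78 °C, the chloride may homocouple during metalation, or the barium may be insufficiently active.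

The fallback sets out from aldehyde 12 and comes back at hydroxy amide 21; it makes chloride 19 unnecessary by building the C3=C4 alkene through carbometalation and cross-coupling.
- Zinc-mediated Barbier propargylation of 12 (propargyl bromide, Zn, THF/aq. NH4Cl) should give (3E,7S)-9-hydroxy-N,N,3,7-tetramethyldodec-3-en-11-ynamide F6.
- Zirconium-catalysed methylalumination (Me3Al, Cp2ZrCl2, CH2Cl2) followed by iodinolysis should give (3E,7S,11E)-9-hydroxy-12-iodo-N,N,3,7,11-pentamethyldodeca-3,11-dienamide F7, the E geometry following from syn addition.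
- Separately, Wittig methylenation of commercial furan-3-carbaldehyde would give 3-ethenylfuran F8.
- Hydroboration of F8 with 9-BBN would give 9-[2-(furan-3-yl)ethyl]-9-borabicyclo[3.3.1]nonane F9.
- Suzuki–Miyaura B-alkyl coupling of F9 with F7 (PdCl2(dppf), AsPh3, Cs2CO3, DMF/THF/H2O) should give 21.

**Step 11.** The organolithium may deprotonate the C13 methylene, which is flanked by the amide carbonyl and the alkene, instead of adding to the carbonyl, so that amide returns on work-up; the alkene may also migrate into conjugation during the basic quench.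

The fallback sets out from hydroxy amide 21 and comes back at the target 25; it goes through the aldehyde oxidation level and so avoids a strongly basic reagent at the amide.
- Cp2Zr(H)Cl in THF at rt (one extra equivalent for the free hydroxyl) is known to reduce tertiary amides to aldehydes and should give (3E,7S,11E)-14-(furan-3-yl)-9-hydroxy-3,7,11-trimethyltetradeca-3,11-dienal F10.
- Isobutylmagnesium bromide (THF, −78 °C) would add to F10 to give (6E,10S,14E)-17-(furan-3-yl)-2,6,10,14-tetramethylheptadeca-6,14-diene-4,12-diol F11.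
- Pyridine-buffered Dess–Martin oxidation of both carbinols of F11 should give 25 directly.

**Further compounds**

F1 | step 4 | ethyl (2E,6S)-8-[(tert-butyldimethylsilyl)oxy]-2,6-dimethyloct-2-enoate | CCOC(=O)/C(C)=C/CC[C@H](C)CCO[Si](C)(C)C(C)(C)C
F2 | step 4 | (2E,6S)-8-[(tert-butyldimethylsilyl)oxy]-2,6-dimethyloct-2-enoic acid | OC(=O)/C(C)=C/CC[C@H](C)CCO[Si](C)(C)C(C)(C)C
F3 | step 4 | (2E,6S)-8-[(tert-butyldimethylsilyl)oxy]-2,6-dimethyloct-2-enoyl chloride | ClC(=O)/C(C)=C/CC[C@H](C)CCO[Si](C)(C)C(C)(C)C
F4 | step 4 | (3E,7S)-9-[(tert-butyldimethylsilyl)oxy]-1-diazo-3,7-dimethylnon-3-en-2-one | [N-]=[N+]=CC(=O)/C(C)=C/CC[C@H](C)CCO[Si](C)(C)C(C)(C)C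
F5 | step 4 | (3E,7S)-9-[(tert-butyldimethylsilyl)oxy]-3,7-dimethylnona-1,3-dien-1-one | O=C=C/C(C)=C/CC[C@H](C)CCO[Si](C)(C)C(C)(C)C
F6 | step 10 | (3E,7S)-9-hydroxy-N,N,3,7-tetramethyldodec-3-en-11-ynamide | CN(C)C(=O)C/C(C)=C/CC[C@H](C)CC(O)CC#C
F7 | step 10 | (3E,7S,11E)-9-hydroxy-12-iodo-N,N,3,7,11-pentamethyldodeca-3,11-dienamide | CN(C)C(=O)C/C(C)=C/CC[C@H](C)CC(O)C/C(C)=C/I
F8 | step 10 | 3-ethenylfuran | C=Cc1ccoc1
F9 | step 10 | 9-[2-(furan-3-yl)ethyl]-9-borabicyclo[3.3.1]nonane | C(Cc1ccoc1)B1C2CCCC1CCC2
F10 | step 11 | (3E,7S,11E)-14-(furan-3-yl)-9-hydroxy-3,7,11-trimethyltetradeca-3,11-dienal | O=CC/C(C)=C/CC[C@H](C)CC(O)C/C(C)=C/CCc1ccoc1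
F11 | step 11 | (6E,10S,14E)-17-(furan-3-yl)-2,6,10,14-tetramethylheptadeca-6,14-diene-4,12-diol | CC(C)CC(O)C/C(C)=C/CC[C@H](C)CC(O)C/C(C)=C/CCc1ccoc1
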